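**Strategy.** The α-methylene-γ-butyrolactone is cis-fused to the cyclohexene through C3a–C7a (benzofuranone numbering), a bond shared by both rings. Disconnecting it together with the lactone bonds at C2 turns the bicycle into an acyclic (Z)-allenyl aldehyde plus CO. A ruthenium-catalysed allenic hetero-Pauson–Khand (2+2+1) reaction forges C3a–C7a, closes carbocycle and lactone, leaves the exocyclic methylene, and sets both ring-fusion stereocenters from the one carbinol center (C4) set by catalysis. The alkene geometry of the precursor is fixed in a dihydropyranone ring built from (S)-citronellic acid, which supplies the side-chain stereocenter. The lactone is opened by an acetylide; asymmetric transfer hydrogenation and SN2′ hydride delivery give the allenyl carbinol.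

Key step: step 11

Remarks on the chemistry: compounds 1, 3, 11 and 20 are taken as commercial. The acetal carbon of the tetrahydropyranyl group is stereorandom, so 11–14 are epimer mixtures at that center only; it is excised in step 8. Compounds 4–9 are mixtures at the two transient ring stereocenters that step 5 removes.

Step 1
Reactants: 1 4-hydroxybutan-2-one
Product: 2 4-(tert-butyldimethylsilyloxy)butan-2-one
Conditions: TBSCl, imidazole, CH2Cl2, 0 °C → rt
Reagents that add atoms: tert-butyldimethylsilyl chloride, CC(C)(C)[Si](C)(C)Cl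
Why: Imidazole-promoted O-silylation of the primary alcohol is fast at 0 °C and masks the hydroxyl that would otherwise quench the enediolate in step 2.

Step 2
Reactants: 3 (S)-citronellic acid; 2 4-(tert-butyldimethylsilyloxy)butan-2-one
Product: 5 4-hydroxy-4-methyl-3-[(2S)-6-methylhept-5-en-2-yl]oxan-2-one, via hydroxy acid 4 (not isolated)
Conditions: LiN(iPr)2 (2.2 equiv), THF, −78 → 0 °C; then 2, −78 °C; then 1 M HCl, THF, rt
Reagents that add atoms: none
Why: Aldol addition of the lithium enediolate (carboxylic acid dianion) of 3 to the methyl ketone, then acid-mediated desilylation and δ-lactonization on work-up; the two new ring stereocenters form unselectively but are erased in step 5, and the purchased (S)-methyl-bearing carbon is not touched.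

Step 3
Reactants: 5 4-hydroxy-4-methyl-3-[(2S)-6-methylhept-5-en-2-yl]oxan-2-one
Product: 7 4-hydroxy-3-[(2S)-5-hydroxypentan-2-yl]-4-methyloxan-2-one, via aldehyde 6 (not isolated)
Conditions: O3, CH2Cl2–MeOH (4:1), −78 °C; then NaBH4, −78 → −20 °C
Reagents that add atoms: ozone, [O-][O+]=O
Why: Ozonolysis of the only alkene present, with NaBH4 reduction of the resulting aldehyde at low temperature where the lactone should survive, unveils the primary alcohol of the side chain.

Step 4
Reactants: 7 4-hydroxy-3-[(2S)-5-hydroxypentan-2-yl]-4-methyloxan-2-one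
Product: 8 3-[(2S)-5-(tert-butyldiphenylsilyloxy)pentan-2-yl]-4-hydroxy-4-methyloxan-2-one
Conditions: TBDPSCl, imidazole, DMF, rt
Reagents that add atoms: tert-butyl(chloro)diphenylsilane, CC(C)(C)[Si](Cl)(c1ccccc1)c1ccccc1
Why: Silylation with the bulky chlorosilane is selective for the primary over the tertiary hydroxyl.

Step 5
Reactants: 8 3-[(2S)-5-(tert-butyldiphenylsilyloxy)pentan-2-yl]-4-hydroxy-4-methyloxan-2-one
Product: 10 3-[(2S)-5-(tert-butyldiphenylsilyloxy)pentan-2-yl]-4-methyl-5,6-dihydro-2H-pyran-2-one, via tertiary mesylate 9 (not isolated)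
Conditions: MsCl, Et3N, CH2Cl2, 0 °C → rt; then DBU, rt
Reagents that add atoms: none
Why: Mesylation of the tertiary alcohol and E1cB elimination through the lactone enolate, with DBU equilibrating any non-conjugated isomers, should give the conjugated endocyclic tetrasubstituted alkene, whose geometry (ring CH2 cis to the carbonyl carbon) is fixed by the ring.

Step 6
Reactants: 10 3-[(2S)-5-(tert-butyldiphenylsilyloxy)pentan-2-yl]-4-methyl-5,6-dihydro-2H-pyran-2-one; 11 2-(prop-2-yn-1-yloxy)oxane
Product: 13 (5Z)-8-hydroxy-6-methyl-1-(oxan-2-yloxy)-5-[(2S)-5-(tert-butyldiphenylsilyloxy)pentan-2-yl]oct-5-en-2-yn-4-one, via lithium acetylide 12 (not isolated)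
Conditions: 11, n-BuLi, THF, −78 °C; then 10, −78 → −40 °C; aq NH4Cl
Reagents that add atoms: none
Why: 1,2-Addition of the lithium acetylide to the lactone carbonyl gives a tetrahedral lithium hemiketal that is stable at low temperature, so no second addition occurs, and it collapses on work-up to the ring-opened ynone, which inherits the Z geometry of the tetrasubstituted alkene from the ring.

Step 7
Reactants: 13 (5Z)-8-hydroxy-6-methyl-1-(oxan-2-yloxy)-5-[(2S)-5-(tert-butyldiphenylsilyloxy)pentan-2-yl]oct-5-en-2-yn-4-one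
Product: 14 (4S,5Z)-6-methyl-1-(oxan-2-yloxy)-5-[(2S)-5-(tert-butyldiphenylsilyloxy)pentan-2-yl]oct-5-en-2-yne-4,8-diol
Conditions: Ru[(R,R)-TsDPEN](p-cymene) (preformed amido complex, 2 mol %), iPrOH, rt
Reagents that add atoms: none
Why: Noyori asymmetric transfer hydrogenation of the alkynyl ketone: with the slim alkynyl group in the π-binding site and the bulky alkenyl group in the alkyl site, the (R,R)-catalyst is expected to deliver hydride to the face that gives the (4S)-carbinol (catalyst control; the free primary alcohol is tolerated).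

Step 8
Reactants: 14 (4S,5Z)-6-methyl-1-(oxan-2-yloxy)-5-[(2S)-5-(tert-butyldiphenylsilyloxy)pentan-2-yl]oct-5-en-2-yne-4,8-diol
Product: 15 (3Z,5S)-3-methyl-4-[(2S)-5-(tert-butyldiphenylsilyloxy)pentan-2-yl]octa-3,6,7-triene-1,5-diol
Conditions: LiAlH4 (excess), Et2O, 0 °C → reflux
Reagents that add atoms: none
Why: Hydroxyl-directed trans-hydroalumination of the propargylic alcohol places hydride on the alkyne carbon next to the carbinol and aluminium on the far one, and 1,2-elimination of the tetrahydropyranyloxide then gives the terminal allene (SN2′-type reduction); the carbinol stereocenter is not involved.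

Step 9
Reactants: 15 (3Z,5S)-3-methyl-4-[(2S)-5-(tert-butyldiphenylsilyloxy)pentan-2-yl]octa-3,6,7-triene-1,5-diol
Product: 16 bis(triethylsilyl) ether of 15
Conditions: TESCl (2.5 equiv), imidazole, DMAP (cat.), DMF, 0 °C → rt
Reagents that add atoms: chlorotriethylsilane, CC[Si](Cl)(CC)CC
Why: Exhaustive silylation sets up the primary silyl ether for direct oxidation and protects the allenyl carbinol, which would otherwise close a lactol onto the aldehyde.

Step 10
Reactants: 16 bis(triethylsilyl) ether of 15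
Product: 17 (3Z,5S)-3-methyl-4-[(2S)-5-(tert-butyldiphenylsilyloxy)pentan-2-yl]-5-(triethylsilyloxy)octa-3,6,7-trienal
Conditions: (COCl)2, DMSO, CH2Cl2, −78 → −30 °C; then Et3N, −78 → −20 °C
Reagents that add atoms: none
Why: Under Swern conditions the primary triethylsilyl ether is cleaved by the activated DMSO–chloride system and oxidized in the same operation, whereas the secondary triethylsilyl ether is retained; low temperature limits migration of the β,γ-double bond.

Step 11
Reactants: 17 (3Z,5S)-3-methyl-4-[(2S)-5-(tert-butyldiphenylsilyloxy)pentan-2-yl]-5-(triethylsilyloxy)octa-3,6,7-trienal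
Product: 18 (3aR,4S,7aR)-5-[(2S)-5-(tert-butyldiphenylsilyloxy)pentan-2-yl]-6-methyl-3-methylidene-4-(triethylsilyloxy)-3a,4,7,7a-tetrahydro-1-benzofuran-2(3H)-one
Conditions: Ru3(CO)12 (5 mol %), CO (20 atm), 1,4-dioxane, 120 °C
Reagents that add atoms: carbon monoxide, [C-]#[O+]
Why: Zerovalent ruthenium carbonyl binds the aldehyde and the proximal π bond of the allene and couples them oxidatively to a 2-oxaruthenacyclopentane in which the new C–C bond (C3a–C7a) joins the aldehyde carbon to the inner allene carbon; CO insertion into the Ru–C(sp2) bond and C–O reductive elimination then release the lactone, and the untouched distal allene π bond becomes the exocyclic methylene. This is the allenic hetero-Pauson–Khand reaction, a (2+2+1) cyclocarbonylation known for allenyl aldehydes with Ru3(CO)12 under CO (and with Mo(CO)6/DMSO) to give cis-fused α-methylene-γ-butyrolactones. The cyclohexene closes in a 6-exo mode with respect to both π components (the central allene carbon and the carbonyl oxygen stay outside the carbocycle), and the lactone closes as the five-membered ring of the carbonylative annulation, with CO supplying C2. The cis ring fusion (C3a, C7a) should follow from the five-membered oxametallacycle, which bridges cis positions of the forming six-membered ring without strain; the configuration of C3a relative to C4 is controlled by the silyloxy stereocenter, which should sit pseudoaxial to avoid A(1,2) strain with the branched C5 substituent, so that the ruthenium-bearing allene carbon adds on the face anti to OSiEt3 (3a,4-trans). The step needs proximal-over-distal allene selectivity, inertness of the tetrasubstituted alkene and survival of the β,γ-unsaturated aldehyde: the Z geometry preorganizes the six-membered closure, the tetrasubstituted alkene is too hindered to bind, and the neutral, base-free medium disfavors enolization-driven double-bond migration.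

Step 12
Reactants: 18 (3aR,4S,7aR)-5-[(2S)-5-(tert-butyldiphenylsilyloxy)pentan-2-yl]-6-methyl-3-methylidene-4-(triethylsilyloxy)-3a,4,7,7a-tetrahydro-1-benzofuran-2(3H)-one
Product: 19 (3aS,4S,7aR)-5-[(2S)-5-(tert-butyldiphenylsilyloxy)pentan-2-yl]-4-hydroxy-6-methyl-3-methylidene-3a,4,7,7a-tetrahydro-1-benzofuran-2(3H)-one
Conditions: HF·pyridine, pyridine, THF, 0 °C
Reagents that add atoms: none
Why: Buffered HF·pyridine cleaves the secondary triethylsilyl ether much faster than the primary tert-butyldiphenylsilyl ether (selective desilylation).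

Step 13
Reactants: 19 (3aS,4S,7aR)-5-[(2S)-5-(tert-butyldiphenylsilyloxy)pentan-2-yl]-4-hydroxy-6-methyl-3-methylidene-3a,4,7,7a-tetrahydro-1-benzofuran-2(3H)-one; 20 (R)-2-methylbutanoic acid
Product: 21 (3aR,4S,7aR)-5-[(2S)-5-(tert-butyldiphenylsilyloxy)pentan-2-yl]-6-methyl-3-methylidene-2-oxo-2,3,3a,4,7,7a-hexahydro-1-benzofuran-4-yl (2R)-2-methylbutanoate
Conditions: EDC·HCl, DMAP, CH2Cl2, 0 °C → rt
Reagents that add atoms: none
Why: Steglich esterification (carbodiimide/DMAP) of the hindered allylic alcohol with the enantiopure acid; the α-stereocenter of the acid should not epimerize under these mild conditions and the primary hydroxyl is still silyl-protected.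

Step 14
Reactants: 21 (3aR,4S,7aR)-5-[(2S)-5-(tert-butyldiphenylsilyloxy)pentan-2-yl]-6-methyl-3-methylidene-2-oxo-2,3,3a,4,7,7a-hexahydro-1-benzofuran-4-yl (2R)-2-methylbutanoate
Product: 22 (3aR,4S,7aR)-5-[(2S)-5-hydroxypentan-2-yl]-6-methyl-3-methylidene-2-oxo-2,3,3a,4,7,7a-hexahydro-1-benzofuran-4-yl (2R)-2-methylbutanoate
Conditions: HF·pyridine (excess), THF, 0 °C → rt
Reagents that add atoms: none
Why: Fluoride-mediated cleavage of the Si–O bond of the primary silyl ether under non-basic conditions should leave the α-methylene lactone and the ester intact.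

**Compound list**

1 | 4-hydroxybutan-2-one | CC(=O)CCO | starting material
2 | 4-(tert-butyldimethylsilyloxy)butan-2-one | CC(=O)CCO[Si](C)(C)C(C)(C)C | intermediate
3 | (S)-citronellic acid, (3S)-3,7-dimethyloct-6-enoic acid | OC(=O)C[C@@H](C)CCC=C(C)C | starting material
4 | 3-hydroxy-3-methyl-2-[(2S)-6-methylhept-5-en-2-yl]-5-(tert-butyldimethylsilyloxy)pentanoic acid (diastereomer mixture at C2/C3) | OC(=O)C([C@@H](C)CCC=C(C)C)C(C)(O)CCO[Si](C)(C)C(C)(C)C | intermediate (not isolated)
5 | 4-hydroxy-4-methyl-3-[(2S)-6-methylhept-5-en-2-yl]oxan-2-one (diastereomer mixture at C3/C4) | CC1(O)CCOC(=O)C1[C@@H](C)CCC=C(C)C | intermediate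
6 | (4S)-4-(4-hydroxy-4-methyl-2-oxooxan-3-yl)pentanal | CC1(O)CCOC(=O)C1[C@@H](C)CCC=O | intermediate (not isolated)
7 | 4-hydroxy-3-[(2S)-5-hydroxypentan-2-yl]-4-methyloxan-2-one | CC1(O)CCOC(=O)C1[C@@H](C)CCCO | intermediate
8 | 3-[(2S)-5-(tert-butyldiphenylsilyloxy)pentan-2-yl]-4-hydroxy-4-methyloxan-2-one | CC1(O)CCOC(=O)C1[C@@H](C)CCCO[Si](c2ccccc2)(c2ccccc2)C(C)(C)C | intermediate
9 | tertiary methanesulfonate of 8 | CC1(OS(C)(=O)=O)CCOC(=O)C1[C@@H](C)CCCO[Si](c2ccccc2)(c2ccccc2)C(C)(C)C | intermediate (not isolated)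
10 | 3-[(2S)-5-(tert-butyldiphenylsilyloxy)pentan-2-yl]-4-methyl-5,6-dihydro-2H-pyran-2-one | CC1=C([C@@H](C)CCCO[Si](c2ccccc2)(c2ccccc2)C(C)(C)C)C(=O)OCC1 | intermediate
11 | 2-(prop-2-yn-1-yloxy)oxane (tetrahydropyranyl ether of propargyl alcohol, racemic) | C#CCOC1CCCCO1 | starting material
12 | lithium acetylide of 11 | [Li]C#CCOC1CCCCO1 | intermediate (not isolated)
13 | (5Z)-8-hydroxy-6-methyl-1-(oxan-2-yloxy)-5-[(2S)-5-(tert-butyldiphenylsilyloxy)pentan-2-yl]oct-5-en-2-yn-4-one | OCC/C(C)=C(/[C@@H](C)CCCO[Si](c1ccccc1)(c1ccccc1)C(C)(C)C)C(=O)C#CCOC1CCCCO1 | intermediate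
14 | (4S,5Z)-6-methyl-1-(oxan-2-yloxy)-5-[(2S)-5-(tert-butyldiphenylsilyloxy)pentan-2-yl]oct-5-en-2-yne-4,8-diol | OCC/C(C)=C(/[C@@H](C)CCCO[Si](c1ccccc1)(c1ccccc1)C(C)(C)C)[C@@H](O)C#CCOC1CCCCO1 | intermediate
15 | (3Z,5S)-3-methyl-4-[(2S)-5-(tert-butyldiphenylsilyloxy)pentan-2-yl]octa-3,6,7-triene-1,5-diol | OCC/C(C)=C(/[C@@H](C)CCCO[Si](c1ccccc1)(c1ccccc1)C(C)(C)C)[C@@H](O)C=C=C | intermediate
16 | bis(triethylsilyl) ether of 15, (3Z,5S)-configured | CC[Si](CC)(CC)OCC/C(C)=C(/[C@@H](C)CCCO[Si](c1ccccc1)(c1ccccc1)C(C)(C)C)[C@@H](O[Si](CC)(CC)CC)C=C=C | intermediate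
17 | (3Z,5S)-3-methyl-4-[(2S)-5-(tert-butyldiphenylsilyloxy)pentan-2-yl]-5-(triethylsilyloxy)octa-3,6,7-trienal | O=CC/C(C)=C(/[C@@H](C)CCCO[Si](c1ccccc1)(c1ccccc1)C(C)(C)C)[C@@H](O[Si](CC)(CC)CC)C=C=C | intermediate
18 | (3aR,4S,7aR)-5-[(2S)-5-(tert-butyldiphenylsilyloxy)pentan-2-yl]-6-methyl-3-methylidene-4-(triethylsilyloxy)-3a,4,7,7a-tetrahydro-1-benzofuran-2(3H)-one | C=C1C(=O)O[C@@H]2CC(C)=C([C@@H](C)CCCO[Si](c3ccccc3)(c3ccccc3)C(C)(C)C)[C@@H](O[Si](CC)(CC)CC)[C@H]12 | intermediate
19 | (3aS,4S,7aR)-5-[(2S)-5-(tert-butyldiphenylsilyloxy)pentan-2-yl]-4-hydroxy-6-methyl-3-methylidene-3a,4,7,7a-tetrahydro-1-benzofuran-2(3H)-one | C=C1C(=O)O[C@@H]2CC(C)=C([C@@H](C)CCCO[Si](c3ccccc3)(c3ccccc3)C(C)(C)C)[C@@H](O)[C@H]12 | intermediate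
20 | (R)-2-methylbutanoic acid | CC[C@@H](C)C(=O)O | starting material
21 | (3aR,4S,7aR)-5-[(2S)-5-(tert-butyldiphenylsilyloxy)pentan-2-yl]-6-methyl-3-methylidene-2-oxo-2,3,3a,4,7,7a-hexahydro-1-benzofuran-4-yl (2R)-2-methylbutanoate | C=C1C(=O)O[C@@H]2CC(C)=C([C@@H](C)CCCO[Si](c3ccccc3)(c3ccccc3)C(C)(C)C)[C@@H](OC(=O)[C@H](C)CC)[C@H]12 | intermediate
22 | (3aR,4S,7aR)-5-[(2S)-5-hydroxypentan-2-yl]-6-methyl-3-methylidene-2-oxo-2,3,3a,4,7,7a-hexahydro-1-benzofuran-4-yl (2R)-2-methylbutanoate | C=C1C(=O)O[C@@H]2CC(C)=C([C@@H](C)CCCO)[C@@H](OC(=O)[C@H](C)CC)[C@H]12 | target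

**Step count.** Total: 14 steps. Longest linear sequence: 14 steps (steps 1–14 from 1; 13 steps from 3).

**Steps most likely to fail**

Step 11. Facial discrimination at the allene relative to the silyloxy-bearing carbon may be low, and at 120 °C the β,γ-double bond of the aldehyde may migrate into conjugation, or the aldehyde may lose CO, before the metallacycle forms. The fallback is a stepwise allylmetal route at room temperature that sets out from 17. (Bu3Sn)2 with [Pd(allyl)Cl]2 (cat.) in THF adds Sn–Sn across the allene, and the allylstannane so formed closes onto the aldehyde through a cyclic transition state. After hydrolysis of the O–Sn bond this should give the cis-hydroxy vinylstannane, (ring centers as in 18) 3-methyl-4-[(2S)-5-(tert-butyldiphenylsilyloxy)pentan-2-yl]-6-[1-(tributylstannyl)ethenyl]-5-(triethylsilyloxy)cyclohex-3-en-1-ol F1. I2 in CH2Cl2 at 0 °C converts it into the corresponding 6-(1-iodoethenyl)cyclohexenol F2. Pd(PPh3)4 (cat.), CO (1 atm), Et3N, MeCN, 50 °C then closes the α-methylene lactone by carbonylative lactonization and comes back to the route at 18.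

Step 7. Enantioface discrimination may be poor because both ketone substituents are unsaturated and the catalyst may bind the alkenyl instead of the alkynyl group. The fallback sets out from 13. Luche reduction (NaBH4, CeCl3·7H2O, MeOH, −78 °C) gives 14 together with its carbinol epimer, the (4R,5Z)-diol F3; the two are diastereomers and should separate by chromatography. F3 is inverted by Mitsunobu reaction with 4-nitrobenzoic acid (PPh3, DIAD, THF; the primary alcohol is esterified as well) to the (4S,5Z)-bis(4-nitrobenzoate) F4. Methanolysis (K2CO3, MeOH) comes back to the route at 14.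

Step 10. The amine base may move the β,γ-double bond into conjugation, or the oxidation may not discriminate fully between the two silyl ethers. The fallback sets out from 16. PPTS in MeOH–CH2Cl2 at −10 °C cleaves only the primary silyl ether and gives (3Z,5S)-3-methyl-4-[(2S)-5-(tert-butyldiphenylsilyloxy)pentan-2-yl]-5-(triethylsilyloxy)octa-3,6,7-trien-1-ol F5. Buffered Dess–Martin periodinane (NaHCO3, CH2Cl2, 0 °C) oxidizes it without amine base and comes back to the route at 17.

Further compounds
F1 | step 11 | 3-methyl-4-[(2S)-5-(tert-butyldiphenylsilyloxy)pentan-2-yl]-6-[1-(tributylstannyl)ethenyl]-5-(triethylsilyloxy)cyclohex-3-en-1-ol, hydroxyl cis to the stannylvinyl group, silyloxy trans to it | C=C([Sn](CCCC)(CCCC)CCCC)[C@@H]1[C@H](O)CC(C)=C([C@@H](C)CCCO[Si](c2ccccc2)(c2ccccc2)C(C)(C)C)[C@H]1O[Si](CC)(CC)CC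
F2 | step 11 | 6-(1-iodoethenyl)-3-methyl-4-[(2S)-5-(tert-butyldiphenylsilyloxy)pentan-2-yl]-5-(triethylsilyloxy)cyclohex-3-en-1-ol, ring centers as in F1 | C=C(I)[C@@H]1[C@H](O)CC(C)=C([C@@H](C)CCCO[Si](c2ccccc2)(c2ccccc2)C(C)(C)C)[C@H]1O[Si](CC)(CC)CC
F3 | step 7 | (4R,5Z)-6-methyl-1-(oxan-2-yloxy)-5-[(2S)-5-(tert-butyldiphenylsilyloxy)pentan-2-yl]oct-5-en-2-yne-4,8-diol | OCC/C(C)=C(/[C@@H](C)CCCO[Si](c1ccccc1)(c1ccccc1)C(C)(C)C)[C@H](O)C#CCOC1CCCCO1
F4 | step 7 | (4S,5Z)-6-methyl-1-(oxan-2-yloxy)-5-[(2S)-5-(tert-butyldiphenylsilyloxy)pentan-2-yl]oct-5-en-2-yne-4,8-diyl bis(4-nitrobenzoate) | O=C(OCC/C(C)=C(/[C@@H](C)CCCO[Si](c1ccccc1)(c1ccccc1)C(C)(C)C)[C@@H](OC(=O)c1ccc(cc1)[N+](=O)[O-])C#CCOC1CCCCO1)c1ccc(cc1)[N+](=O)[O-]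
F5 | step 10 | (3Z,5S)-3-methyl-4-[(2S)-5-(tert-butyldiphenylsilyloxy)pentan-2-yl]-5-(triethylsilyloxy)octa-3,6,7-trien-1-ol | OCC/C(C)=C(/[C@@H](C)CCCO[Si](c1ccccc1)(c1ccccc1)C(C)(C)C)[C@@H](O[Si](CC)(CC)CC)C=C=C
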